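The trimer, read as catechin-(4α→8)-gallocatechin-(4β→8)-catechin, is cut at the upper interflavan bond, from C4 of the top catechin C ring to C8 of the gallocatechin A ring. The key step exploits two features. C4 is benzylic to a 5,7-dioxygenated A ring and ionises readily, and C8 is the most nucleophilic free A-ring carbon of the lower dimer. One Lewis-acid operation joins an 8-bromo-capped, 3-O-acetyl, 4-alkoxy catechin to the dimer and sets C4 (3,4-trans) under control of the 3β-acetoxy group. The dimer partner is a glutarate-bridged macrocycle. Its tether has earlier enforced the unusual 3,4-cis lower linkage and now serves as protection.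

Key step: step 10

Remark on the chemistry: the stereodescriptors translate to 2R,3S in all three units, a 3,4-trans (4α) upper linkage and a 3,4-cis (4β) lower linkage. (+)-Gallocatechin is assumed to be purchasable like (+)-catechin. The C4 configuration drawn for 4, 5 and 8 (4β) is lost on ionisation and does not affect the outcome.

Step 1
Reactants: 1 (+)-catechin
Product: 2 5,7,3',4'-tetra-O-benzyl-(+)-catechin
Conditions: BnBr, K2CO3, DMF, 0 °C to rt
Reagents that add atoms: benzyl bromide, BrCc1ccccc1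
Why: Williamson etherification alkylates the four acidic phenols while the secondary 3-OH stays free under carbonate conditions, and no stereocentre is touched.

Step 2
Reactants: 2 5,7,3',4'-tetra-O-benzyl-(+)-catechin
Product: 3 8-bromo-5,7,3',4'-tetra-O-benzyl-(+)-catechin
Conditions: NBS (1 equiv), CH2Cl2, −78 °C to rt
Reagents that add atoms: N-bromosuccinimide, O=C1CCC(=O)N1Br
Why: Electrophilic aromatic bromination should go to C8, the most electron-rich and least hindered A-ring carbon (C6 lies between two benzyloxy groups), and installs the cap that later stops the electrophile from acting as its own nucleophile.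

Step 3
Reactants: 3 8-bromo-5,7,3',4'-tetra-O-benzyl-(+)-catechin
Product: 4 (2R,3S,4S)-8-bromo-4β-(2-ethoxyethoxy)-5,7,3',4'-tetra-O-benzylcatechin
Conditions: DDQ, EtOCH2CH2OH, CH2Cl2, rt
Reagents that add atoms: 2-ethoxyethanol, CCOCCO
Why: DDQ-mediated benzylic C–H oxidation (oxidative etherification) is specific for C4, which is activated by the 5,7-dioxygenated A ring, and the alcohol is expected to add pseudo-axially on the β face, anti to the C2 aryl group.

Step 4
Reactants: 4 (2R,3S,4S)-8-bromo-4β-(2-ethoxyethoxy)-5,7,3',4'-tetra-O-benzylcatechin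
Product: 5 (2R,3S,4S)-3-O-acetyl-8-bromo-4β-(2-ethoxyethoxy)-5,7,3',4'-tetra-O-benzylcatechin
Conditions: Ac2O, DMAP (cat.), pyridine, rt
Reagents that add atoms: acetic anhydride, CC(=O)OC(C)=O
Why: DMAP-catalysed O-acylation of the only free hydroxyl installs the β-face-shielding 3-acetoxy group without disturbing the base-stable C4 ether.

Step 5
Reactants: 6 (+)-gallocatechin
Product: 7 5,7,3',4',5'-penta-O-benzyl-(+)-gallocatechin
Conditions: BnBr, K2CO3, degassed DMF, Ar, 0 °C to rt
Reagents that add atoms: benzyl bromide, BrCc1ccccc1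
Why: Williamson etherification of the five phenols, run with strict exclusion of oxygen to protect the pyrogallol ring from base-promoted autoxidation, leaves the 3-OH and both stereocentres untouched.

Step 6
Reactants: 7 5,7,3',4',5'-penta-O-benzyl-(+)-gallocatechin
Product: 8 (2R,3S,4S)-4β-(2-ethoxyethoxy)-5,7,3',4',5'-penta-O-benzylgallocatechin
Conditions: DDQ, EtOCH2CH2OH, CH2Cl2, rt
Reagents that add atoms: 2-ethoxyethanol, CCOCCO
Why: The same DDQ oxidative etherification as in step 3 functionalises C4 in preference to C2, because only C4 is conjugated with the two A-ring oxygen donors.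

Step 7
Reactants: 2 5,7,3',4'-tetra-O-benzyl-(+)-catechin
Product: 9 5,7,3',4'-tetra-O-benzylcatechin 3-O-hemiglutarate
Conditions: glutaric anhydride, DMAP (cat.), pyridine, 40 °C
Reagents that add atoms: glutaric anhydride, O=C1CCCC(=O)O1
Why: DMAP-catalysed ring opening of the cyclic anhydride by the 3-OH (acyl transfer) gives the half ester in an addition that loses no atoms and retains C3.

Step 8
Reactants: 8 (2R,3S,4S)-4β-(2-ethoxyethoxy)-5,7,3',4',5'-penta-O-benzylgallocatechin; 9 5,7,3',4'-tetra-O-benzylcatechin 3-O-hemiglutarate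
Product: 10 mixed glutarate diester joining O3 of 8 to O3 of the catechin unit of 9
Conditions: DCC, DMAP (cat.), CH2Cl2, 0 °C to rt
Reagents that add atoms: none
Why: Steglich esterification acylates the hindered secondary 3-OH of 8 under neutral conditions that leave the acid-labile C4 ether intact.

Step 9
Reactants: 10 mixed glutarate diester
Product: 12 nona-O-benzyl-gallocatechin-(4β→8)-catechin 3,3-O-glutarate macrocycle, via tethered flavan-4-yl cation 11 (not isolated)
Conditions: TMSOTf (cat.), CH2Cl2 (ca. 1 mM), −40 to −20 °C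
Reagents that add atoms: none
Why: This is an intramolecular Friedel–Crafts-type flavan-4-yl arylation (tethered interflavan condensation, 14-membered closure) in which the five-carbon diester hangs from the β-oriented O3 of the gallocatechin unit and is too short to let the catechin A ring reach the α face, so its C8 should add to C4 from the β face (3,4-cis) while high dilution suppresses intermolecular attack.

Step 10
Reactants: 5 (2R,3S,4S)-3-O-acetyl-8-bromo-4β-(2-ethoxyethoxy)-5,7,3',4'-tetra-O-benzylcatechin; 12 nona-O-benzyl-gallocatechin-(4β→8)-catechin 3,3-O-glutarate macrocycle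
Product: 14 fully protected trimer (8-bromo-3-O-acetyl-tetra-O-benzylcatechin-(4α→8)-linked to macrocycle 12), via 8-bromo-3-acetoxyflavan-4-yl cation 13 (not isolated)
Conditions: TMSOTf (cat.), CH2Cl2, −78 to −40 °C, 5 and 12 near-equimolar
Reagents that add atoms: none
Why: Catalytic TMSOTf ionises the C4–O bond of 5 to the A-ring-stabilised benzylic cation 13, which is attacked by C8 of the gallocatechin A ring of 12 in an intermolecular Friedel–Crafts alkylation, and loss of the C8 proton restores aromaticity and releases 2-ethoxyethanol. The closest known reaction type is the Lewis-acid-mediated condensation of 4-alkoxyflavan-3-yl acetates with benzylated flavan-3-ol nucleophiles used to build 4→8 proanthocyanidin linkages. No ring is closed; one C–C bond and one stereocentre (C4 of the top unit) are formed. The 3β-acetoxy group shields or bridges the β face of 13, so the bulky dimer should enter from the α face, anti to the C3 substituent, giving the 3,4-trans (4α) linkage while C2 and C3 are untouched. Site selectivity is needed among C8 and C6 of the gallocatechin unit and C6 of the bottom catechin unit: C8 lies between O1 and a single benzyloxy group and is the most electron-rich and least hindered, each C6 is flanked by two benzyloxy groups, and C8 of the bottom unit is already substituted. Chemoselectivity is secured by the C8 bromine of 5, which prevents self-condensation of the electrophile and further growth of 14, and by the low temperature and the acylated, tether-locked lower linkage, which should not re-ionise.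

Step 11
Reactants: 14 fully protected trimer
Product: 15 8-bromo-trideca-O-benzyl-catechin-(4α→8)-gallocatechin-(4β→8)-catechin (three free 3-OH groups)
Conditions: DIBAL-H (excess), CH2Cl2, −78 to 0 °C; aq. Rochelle salt
Reagents that add atoms: none
Why: Reductive ester cleavage with DIBAL-H removes the hindered acetate and both glutarate esters in one operation under non-basic, non-acidic conditions that spare the aryl bromide, the benzyl ethers, the interflavan bonds and all stereocentres.

Step 12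
Reactants: 15 8-bromo-trideca-O-benzyl-catechin-(4α→8)-gallocatechin-(4β→8)-catechin
Product: 16 catechin-(4α→8)-gallocatechin-(4β→8)-catechin (target)
Conditions: H2 (1 atm), Pd(OH)2/C, THF–MeOH–H2O, rt; filtration under Ar, lyophilisation, Sephadex LH-20
Reagents that add atoms: none
Why: Catalytic hydrogenolysis cleaves the thirteen benzyl ethers and the C8–Br cap together, while the C2–O and C4–aryl bonds and the stereocentres are expected to persist under these mild conditions.

Compound list
1 | (+)-catechin, (2R,3S) | Oc1cc(O)c2c(c1)O[C@H](c1ccc(O)c(O)c1)[C@@H](O)C2 | starting material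
2 | 5,7,3',4'-tetra-O-benzyl-(+)-catechin | O(Cc3ccccc3)c1cc(OCc3ccccc3)c2c(c1)O[C@H](c1ccc(OCc3ccccc3)c(OCc3ccccc3)c1)[C@@H](O)C2 | intermediate
3 | 8-bromo-5,7,3',4'-tetra-O-benzyl-(+)-catechin | O(Cc3ccccc3)c1cc(OCc3ccccc3)c2c(c1Br)O[C@H](c1ccc(OCc3ccccc3)c(OCc3ccccc3)c1)[C@@H](O)C2 | intermediate
4 | (2R,3S,4S)-8-bromo-4β-(2-ethoxyethoxy)-5,7,3',4'-tetra-O-benzylcatechin (2,3-trans, 3,4-cis) | O(Cc3ccccc3)c1cc(OCc3ccccc3)c2c(c1Br)O[C@H](c1ccc(OCc3ccccc3)c(OCc3ccccc3)c1)[C@@H](O)[C@H]2OCCOCC | intermediate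
5 | (2R,3S,4S)-3-O-acetyl-8-bromo-4β-(2-ethoxyethoxy)-5,7,3',4'-tetra-O-benzylcatechin | O(Cc3ccccc3)c1cc(OCc3ccccc3)c2c(c1Br)O[C@H](c1ccc(OCc3ccccc3)c(OCc3ccccc3)c1)[C@@H](OC(C)=O)[C@H]2OCCOCC | intermediate
6 | (+)-gallocatechin, (2R,3S) | Oc1cc(O)c2c(c1)O[C@H](c1cc(O)c(O)c(O)c1)[C@@H](O)C2 | starting material
7 | 5,7,3',4',5'-penta-O-benzyl-(+)-gallocatechin | O(Cc3ccccc3)c1cc(OCc3ccccc3)c2c(c1)O[C@H](c1cc(OCc3ccccc3)c(OCc3ccccc3)c(OCc3ccccc3)c1)[C@@H](O)C2 | intermediate
8 | (2R,3S,4S)-4β-(2-ethoxyethoxy)-5,7,3',4',5'-penta-O-benzylgallocatechin | O(Cc3ccccc3)c1cc(OCc3ccccc3)c2c(c1)O[C@H](c1cc(OCc3ccccc3)c(OCc3ccccc3)c(OCc3ccccc3)c1)[C@@H](O)[C@H]2OCCOCC | intermediate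
9 | 5,7,3',4'-tetra-O-benzylcatechin 3-O-hemiglutarate (free acid) | O(Cc3ccccc3)c1cc(OCc3ccccc3)c2c(c1)O[C@H](c1ccc(OCc3ccccc3)c(OCc3ccccc3)c1)[C@@H](OC(=O)CCCC(=O)O)C2 | intermediate
10 | mixed glutarate diester, O3 of 8 to O3 of tetra-O-benzylcatechin | O(Cc3ccccc3)c1cc(OCc3ccccc3)c2c(c1)O[C@H](c1cc(OCc3ccccc3)c(OCc3ccccc3)c(OCc3ccccc3)c1)[C@@H](OC(=O)CCCC(=O)O[C@H]4Cc5c(OCc3ccccc3)cc(OCc3ccccc3)cc5O[C@@H]4c6ccc(OCc3ccccc3)c(OCc3ccccc3)c6)[C@H]2OCCOCC | intermediate
11 | tethered flavan-4-yl cation (C4 of the gallocatechin unit, triflate as counter-ion) | O(Cc3ccccc3)c1cc(OCc3ccccc3)c2c(c1)O[C@H](c1cc(OCc3ccccc3)c(OCc3ccccc3)c(OCc3ccccc3)c1)[C@@H](OC(=O)CCCC(=O)O[C@H]4Cc5c(OCc3ccccc3)cc(OCc3ccccc3)cc5O[C@@H]4c6ccc(OCc3ccccc3)c(OCc3ccccc3)c6)[CH+]2 | intermediate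
12 | nona-O-benzyl-gallocatechin-(4β→8)-catechin 3,3-O-glutarate (14-membered dilactone, 3,4-cis, C8 of the gallocatechin unit free) | O(Cc3ccccc3)c1cc(OCc3ccccc3)c2c(c1)O[C@H](c1cc(OCc3ccccc3)c(OCc3ccccc3)c(OCc3ccccc3)c1)[C@@H](OC(=O)CCCC(=O)O4)[C@H]2c1c(OCc3ccccc3)cc(OCc3ccccc3)c2c1O[C@H](c1ccc(OCc3ccccc3)c(OCc3ccccc3)c1)[C@@H]4C2 | intermediate
13 | 8-bromo-3-acetoxy-tetra-O-benzylflavan-4-yl cation (triflate as counter-ion) | O(Cc3ccccc3)c1cc(OCc3ccccc3)c2c(c1Br)O[C@H](c1ccc(OCc3ccccc3)c(OCc3ccccc3)c1)[C@@H](OC(C)=O)[CH+]2 | intermediate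
14 | protected trimer: 3-O-acetyl-8-bromo-tetra-O-benzylcatechin-(4α→8)-penta-O-benzylgallocatechin-(4β→8)-tetra-O-benzylcatechin, the two lower O3 atoms bridged by glutarate | O(Cc3ccccc3)c1cc(OCc3ccccc3)c2c(c1Br)O[C@H](c1ccc(OCc3ccccc3)c(OCc3ccccc3)c1)[C@@H](OC(C)=O)[C@@H]2c1c(OCc3ccccc3)cc(OCc3ccccc3)c2c1O[C@H](c1cc(OCc3ccccc3)c(OCc3ccccc3)c(OCc3ccccc3)c1)[C@@H](OC(=O)CCCC(=O)O4)[C@H]2c1c(OCc3ccccc3)cc(OCc3ccccc3)c2c1O[C@H](c1ccc(OCc3ccccc3)c(OCc3ccccc3)c1)[C@@H]4C2 | intermediate
15 | 8-bromo-trideca-O-benzyl-catechin-(4α→8)-gallocatechin-(4β→8)-catechin, three free 3-OH | O(Cc3ccccc3)c1cc(OCc3ccccc3)c2c(c1Br)O[C@H](c1ccc(OCc3ccccc3)c(OCc3ccccc3)c1)[C@@H](O)[C@@H]2c1c(OCc3ccccc3)cc(OCc3ccccc3)c2c1O[C@H](c1cc(OCc3ccccc3)c(OCc3ccccc3)c(OCc3ccccc3)c1)[C@@H](O)[C@H]2c1c(OCc3ccccc3)cc(OCc3ccccc3)c2c1O[C@H](c1ccc(OCc3ccccc3)c(OCc3ccccc3)c1)[C@@H](O)C2 | intermediate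
16 | catechin-(4α→8)-gallocatechin-(4β→8)-catechin | Oc1cc(O)c2c(c1)O[C@H](c1ccc(O)c(O)c1)[C@@H](O)[C@@H]2c1c(O)cc(O)c2c1O[C@H](c1cc(O)c(O)c(O)c1)[C@@H](O)[C@H]2c1c(O)cc(O)c2c1O[C@H](c1ccc(O)c(O)c1)[C@@H](O)C2 | target

Total step count: 12. Longest linear sequence: 7 steps (for example steps 5, 6, 8, 9, 10, 11, 12; the other two branches are equally long).

Steps most likely to fail

Step 10. The cation may be captured through C6 of either lower unit. α-Facial selectivity may erode with so large a nucleophile. Slow capture may let the ionised electrophile decay. The fallback makes the nucleophilic site explicit and forms the same bond by ipso-substitution of boron.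
- It sets out from 12. NBS in CH2Cl2 at −78 °C should give the macrocycle brominated at C8 of the gallocatechin unit, F1. Its regiochemistry can be checked, and isomers removed, before 5 is committed.
- Miyaura borylation (B2pin2, Pd(dppf)Cl2, KOAc, dioxane, 90 °C), which tolerates the esters, should give the C8 pinacol boronate of the macrocycle, F2.
- Lewis-acid-promoted coupling of F2 with 5 (TMSOTf, CH2Cl2, −78 °C) replaces boron by C4 of the top unit. The fallback comes back to the route at 14.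

Step 9. Intermolecular oligomerisation may outrun the 14-membered closure. Participation of the 3-O-acyl carbonyl may steer the arene to the α face. Closure may also occur through C6. The fallback gives up the tether.
- It sets out from 8 and an excess of 2, condensed intermolecularly with TiCl4 in CH2Cl2 at 0 °C.
- With a free 3-OH and no participating group, both C4 epimers are expected.
- Chromatography should deliver the 3,4-cis epimer, nona-O-benzyl-gallocatechin-(4β→8)-catechin with both 3-OH groups free, F3. Excess 2 is recovered.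
- F3 takes the place of 12 in the coupling with 5 under the step 10 conditions. This should give the trimer monoacetate, F4.
- DIBAL-H cleavage of the single acetate of F4 comes back to the route at 15.

Step 12. Cleavage of thirteen benzyl ethers may stall. Bromide may poison the catalyst. Acid released by C–Br hydrogenolysis may cleave or scramble the interflavan bonds. The free pyrogallol ring may oxidise in air. The fallback removes the cap separately under non-acidic conditions.
- It sets out from 15. Excess n-BuLi in THF at −78 °C deprotonates the three hydroxyls first and then effects bromine–lithium exchange.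
- A methanol quench should give the debrominated trideca-O-benzyl trimer, F5.
- Halide-free hydrogenolysis of F5 (H2, Pd(OH)2/C, THF–MeOH–H2O) comes back to the route at 16.

Further compounds
F1 | step 10 | macrocycle 12 brominated at C8 of the gallocatechin unit | O(Cc3ccccc3)c1cc(OCc3ccccc3)c2c(c1Br)O[C@H](c1cc(OCc3ccccc3)c(OCc3ccccc3)c(OCc3ccccc3)c1)[C@@H](OC(=O)CCCC(=O)O4)[C@H]2c1c(OCc3ccccc3)cc(OCc3ccccc3)c2c1O[C@H](c1ccc(OCc3ccccc3)c(OCc3ccccc3)c1)[C@@H]4C2
F2 | step 10 | macrocycle 12 bearing a pinacol boronate at C8 of the gallocatechin unit | O(Cc3ccccc3)c1cc(OCc3ccccc3)c2c(c1B5OC(C)(C)C(C)(C)O5)O[C@H](c1cc(OCc3ccccc3)c(OCc3ccccc3)c(OCc3ccccc3)c1)[C@@H](OC(=O)CCCC(=O)O4)[C@H]2c1c(OCc3ccccc3)cc(OCc3ccccc3)c2c1O[C@H](c1ccc(OCc3ccccc3)c(OCc3ccccc3)c1)[C@@H]4C2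
F3 | step 9 | nona-O-benzyl-gallocatechin-(4β→8)-catechin, both 3-OH free | O(Cc3ccccc3)c1cc(OCc3ccccc3)c2c(c1)O[C@H](c1cc(OCc3ccccc3)c(OCc3ccccc3)c(OCc3ccccc3)c1)[C@@H](O)[C@H]2c1c(OCc3ccccc3)cc(OCc3ccccc3)c2c1O[C@H](c1ccc(OCc3ccccc3)c(OCc3ccccc3)c1)[C@@H](O)C2
F4 | step 9 | 3-O-acetyl-8-bromo-trideca-O-benzyl-catechin-(4α→8)-gallocatechin-(4β→8)-catechin, two lower 3-OH free | O(Cc3ccccc3)c1cc(OCc3ccccc3)c2c(c1Br)O[C@H](c1ccc(OCc3ccccc3)c(OCc3ccccc3)c1)[C@@H](OC(C)=O)[C@@H]2c1c(OCc3ccccc3)cc(OCc3ccccc3)c2c1O[C@H](c1cc(OCc3ccccc3)c(OCc3ccccc3)c(OCc3ccccc3)c1)[C@@H](O)[C@H]2c1c(OCc3ccccc3)cc(OCc3ccccc3)c2c1O[C@H](c1ccc(OCc3ccccc3)c(OCc3ccccc3)c1)[C@@H](O)C2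
F5 | step 12 | trideca-O-benzyl-catechin-(4α→8)-gallocatechin-(4β→8)-catechin, no bromine, three free 3-OH | O(Cc3ccccc3)c1cc(OCc3ccccc3)c2c(c1)O[C@H](c1ccc(OCc3ccccc3)c(OCc3ccccc3)c1)[C@@H](O)[C@@H]2c1c(OCc3ccccc3)cc(OCc3ccccc3)c2c1O[C@H](c1cc(OCc3ccccc3)c(OCc3ccccc3)c(OCc3ccccc3)c1)[C@@H](O)[C@H]2c1c(OCc3ccccc3)cc(OCc3ccccc3)c2c1O[C@H](c1ccc(OCc3ccccc3)c(OCc3ccccc3)c1)[C@@H](O)C2
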